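**Plan**

1. Ad hoc numbering: bridge C1(Me)=C2–C3(OH)–C4–C5(Me)(CH2OH)–O6; cyclohexene C7(H)(O6)–C8–C9(H)(Me)–C10(Me)(CH2CH2 to C1)–C11=C12; butenolide C12–C13(=O)–O14–C15H2–C11.
2. Retrosynthesis cuts, in order: C11–C15 and the lactone C–O (enol triflate plus a hydroxymethyl stannane); then C7–C12; then the C1–CH2 bond of the bridge (B-alkyl Suzuki); then the two C7–O acetal bonds. This leaves an aldehyde (C7–C11, fragment A) and a diol alkenyl iodide (C1–C5, fragment B).
3. Enabling feature: C7–O6–C5–CH2OH is a 2-alkoxy-1-ol, the signature of a 1,3-dioxolane (C7, O6, C5, CH2, O) opened at its primary oxygen, and C12 is α to the C13 carbonyl and so can arrive as an enol. One Lewis acid event therefore forms C7–C12, keeps the hindered tertiary ether O6–C7 and releases the CH2OH.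
4. Forward ring order: dioxolane (fragment union), then the 12-membered ring (Suzuki), then the six-membered carbocycle by opening the bridged acetal across the ring (bicyclo[8.2.2] core), then the butenolide.
5. Stereochemistry: C9 from (R)-3-methylglutaric acid monomethyl ester; C10 by aldol alkylation of the lactone enolate anti to the C9 methyl; C5 by a copper–bis(oxazoline) pyruvate aldol; C3 by asymmetric transfer hydrogenation; the Z-alkene by trans-hydroalumination/iodination and stereoretentive coupling; C7 from C10 through the ring (only the cis-1,4 bridge can form).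

Key step: step 16

Assumption: compounds 1, 11 and 13 are taken as commercial, and the acetal carbon C7 of 21–25 is carried as both epimers (drawn without configuration) because it becomes planar in step 16.

**Fragment A**

Step 1
Reactants: 1 (3R)-5-methoxy-3-methyl-5-oxopentanoic acid
Product: 3 (4R)-4-methyloxan-2-one, via hydroxy ester 2 (not isolated)
Conditions: BH3·SMe2, THF, 0 °C to rt; MeOH; then p-TsOH (cat.), PhH, reflux
Reagents that add atoms: none
Why: Borane reduces the free carboxylic acid much faster than the methyl ester and the δ-hydroxy ester then lactonises under acid catalysis (chemoselective reduction, lactonisation), which leaves the C9 stereocentre of 1 untouched.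

Step 2
Reactants: 3 (4R)-4-methyloxan-2-one
Product: 5 (4R)-3,4-dimethyloxan-2-one (C3 epimers), via lithium enolate 4 (not isolated)
Conditions: LiN(i-Pr)2, THF, −78 °C; MeI, −78 to −40 °C
Reagents that add atoms: iodomethane, CI
Why: Kinetic enolate alkylation of the δ-lactone should give mainly the trans product, and the new centre is erased again by enolisation in step 3.

Step 3
Reactants: 5 (4R)-3,4-dimethyloxan-2-one
Product: 7 (3R,4R)-3-(1-hydroxyethyl)-3,4-dimethyloxan-2-one (carbinol epimers), via lithium enolate 6 (not isolated)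
Conditions: LiN(i-Pr)2, THF, −78 °C; MeCHO, −78 °C; AcOH
Reagents that add atoms: acetaldehyde, CC=O
Why: In this aldol addition A(1,2) strain with the enolate methyl holds the C9 methyl pseudoaxial, so acetaldehyde should add to the opposite face and set the quaternary centre C10 with its methyl cis to the C9 methyl, while the carbinol centre is lost in step 4.

Step 4
Reactants: 7 (3R,4R)-3-(1-hydroxyethyl)-3,4-dimethyloxan-2-one
Product: 8 (3S,4R)-3-ethenyl-3,4-dimethyloxan-2-one
Conditions: Burgess reagent (MeO2CN−SO2N+Et3), PhMe, 60 °C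
Reagents that add atoms: none
Why: Syn elimination of the sulfamate ester (Burgess dehydration) can only take a hydrogen from the terminal methyl group because the other β-carbon is quaternary, so the vinyl group should form without touching C10.

Step 5
Reactants: 8 (3S,4R)-3-ethenyl-3,4-dimethyloxan-2-one
Product: 9 (2S,3R)-2-ethenyl-5-hydroxy-N-methoxy-N,2,3-trimethylpentanamide
Conditions: MeNH(OMe)·HCl, AlMe3, CH2Cl2, 0 °C to rt
Reagents that add atoms: N,O-dimethylhydroxylamine hydrochloride, CNOC.Cl
Why: Aminolysis of the lactone by the aluminium amide (Weinreb amide formation) frees the primary alcohol and leaves an acyl group that accepts one carbon nucleophile only.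

Step 6
Reactants: 9 (2S,3R)-2-ethenyl-5-hydroxy-N-methoxy-N,2,3-trimethylpentanamide
Product: 10 (2S,3R)-2-ethenyl-N-methoxy-N,2,3-trimethyl-5-oxopentanamide (fragment A)
Conditions: n-Pr4N[RuO4] (cat.), NMO, 4 Å MS, CH2Cl2, rt
Reagents that add atoms: none
Why: Ley–Griffith oxidation converts the primary alcohol into the aldehyde under neutral conditions, which avoid relactonisation and leave the vinyl group alone.

**Fragment B**

Step 7
Reactants: 11 pent-3-yn-2-one
Product: 12 2-(trimethylsilyloxy)pent-1-en-3-yne
Conditions: Me3SiOTf, Et3N, Et2O, 0 °C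
Reagents that add atoms: trimethylsilyl trifluoromethanesulfonate, C[Si](C)(C)OS(=O)(=O)C(F)(F)F
Why: Soft enolisation and O-silylation give the enol silane on the methyl side, the only enolisable position of the ketone.

Step 8
Reactants: 12 2-(trimethylsilyloxy)pent-1-en-3-yne; 13 methyl pyruvate
Product: 15 methyl (2S)-2-hydroxy-2-methyl-4-oxohept-5-ynoate, via silyl ether 14 (not isolated)
Conditions: [Cu((S,S)-t-Bu-box)](OTf)2 (10 mol %), THF, −78 °C; then 1 M HCl
Reagents that add atoms: none
Why: In this catalytic Mukaiyama aldol addition the pyruvate chelates the bis(oxazoline) complex of divalent copper through both carbonyl groups, one face is shielded by a tert-butyl group, and the tertiary carbinol C5 should thus be set as 2S under catalyst control before acid removes the silyl group.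

Step 9
Reactants: 15 methyl (2S)-2-hydroxy-2-methyl-4-oxohept-5-ynoate
Product: 16 methyl (2S,4S)-2,4-dihydroxy-2-methylhept-5-ynoate
Conditions: Ru[(S,S)-TsDPEN](p-cymene) (cat.), i-PrOH, rt
Reagents that add atoms: none
Why: Noyori-type asymmetric transfer hydrogenation of the ynone, in which the alkyne takes the place of the aryl group in the catalyst pocket, should set the propargylic carbinol C3 as S under catalyst control, and the base-free amido complex avoids retro-aldol cleavage.

Step 10
Reactants: 16 methyl (2S,4S)-2,4-dihydroxy-2-methylhept-5-ynoate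
Product: 18 (2S,4S,5Z)-6-iodo-2-methylhept-5-ene-1,2,4-triol, via alkenylalanate 17 (not isolated)
Conditions: NaAlH2(OCH2CH2OMe)2, THF, 0 °C to rt; then I2, −78 °C
Reagents that add atoms: iodine, II
Why: The hydride reduces the ester to CH2OH and, directed by the propargylic alkoxide, adds H and Al trans across the alkyne with aluminium on the distal carbon, and iodine replaces aluminium with retention, which should give the Z-iodoalkene (iodine cis to C3).

Step 11
Reactants: 18 (2S,4S,5Z)-6-iodo-2-methylhept-5-ene-1,2,4-triol
Product: 19 (2S,4S,5Z)-1,4-bis(tert-butyldimethylsilyloxy)-6-iodo-2-methylhept-5-en-2-ol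
Conditions: TBSCl, imidazole, DMF, rt
Reagents that add atoms: tert-butyldimethylsilyl chloride, CC(C)(C)[Si](C)(C)Cl
Why: Silylation takes the primary and the secondary allylic hydroxyl groups, whereas the tertiary hydroxyl is too hindered to react with the silyl chloride.

Step 12
Reactants: 19 (2S,4S,5Z)-1,4-bis(tert-butyldimethylsilyloxy)-6-iodo-2-methylhept-5-en-2-ol
Product: 20 (2S,4S,5Z)-4-(tert-butyldimethylsilyloxy)-6-iodo-2-methylhept-5-ene-1,2-diol (fragment B)
Conditions: HF·pyridine, pyridine, THF, 0 °C
Reagents that add atoms: none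
Why: Buffered fluoride cleaves the unhindered primary silyl ether much faster than the secondary allylic one, which should leave the 1,2-diol free and C3 protected.

**Union, macrocycle, key step and end game**

Step 13
Reactants: 10 fragment A aldehyde; 20 fragment B diol
Product: 21 open-chain 1,3-dioxolane acetal (ring C2 = C7, both epimers; ring C4 = C5)
Conditions: PPTS (cat.), MgSO4, PhH, 50 °C
Reagents that add atoms: none
Why: Acid-catalysed acetalisation with removal of water joins the fragments as the 1,3-dioxolane, the only cyclic acetal possible while O3 is silylated, and the new acetal centre needs no control because it becomes planar in step 16.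

Step 14
Reactants: 21 open-chain 1,3-dioxolane acetal
Product: 23 macrocyclic acetal (12-membered ring bridged by the dioxolane), via alkylborane 22 (not isolated)
Conditions: 9-BBN, THF, rt to 40 °C; then slow addition to PdCl2(dppf) (cat.), AsPh3, Cs2CO3, DMF/THF/H2O, 50 °C (about 1 mM)
Reagents that add atoms: none
Why: Anti-Markovnikov hydroboration of the only terminal alkene and intramolecular B-alkyl Suzuki–Miyaura coupling with the alkenyl iodide under high dilution should close the 12-membered ring with retention of the Z geometry.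

Step 15
Reactants: 23 macrocyclic acetal (Weinreb amide)
Product: 24 macrocyclic β-keto ester
Conditions: MeOAc, LiN(SiMe3)2, THF, −78 °C; then 23, −78 to 0 °C; AcOH
Reagents that add atoms: methyl acetate, CC(=O)OC
Why: Acylation of the lithium enolate of methyl acetate by the Weinreb amide (Claisen-type condensation) stops at the chelated tetrahedral adduct, which should give the β-keto ester on work-up.

Step 16
Reactants: 24 macrocyclic β-keto ester
Product: 27 bicyclic β-keto ester (bicyclo[8.2.2] core; free CH2OH on C5), via silyl enol ether 25 (not isolated), via oxocarbenium ion 26 (not isolated)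
Conditions: Me3SiOTf, Et3N, CH2Cl2, 0 °C; then TiCl4, −78 to −40 °C; H2O
Reagents that add atoms: none
Why: TiCl4 binds the less hindered primary oxygen of the dioxolane and breaks its bond to C7, so that an oxocarbenium ion C7=O6(+) forms inside the 12-membered ring with the tertiary ether oxygen retained and the primary oxygen held on titanium; the β-silyloxy enoate on C10 then attacks C7 through C12 and loses Me3SiCl. The closest known reaction types are the Mukaiyama addition of enol silanes to acetals and the Lewis acid opening of cyclic acetals by π-nucleophiles, which likewise keeps one acetal oxygen as an ether and frees the other as an alcohol. The one ring closed is the six-membered carbocycle C7–C8–C9–C10–C11–C12, by a 6-(enolendo)-exo-trig attack across the macrocycle, which converts the bridged bicyclo[9.2.1] acetal into the bicyclo[8.2.2] core. The new stereocentre C7 is controlled by the ring: O6 and the C10–CH2 bond both belong to the 12-membered ring, so C11–C12 can bridge C10 and C7 only as the cis-1,4 isomer, and the fixed configuration at C10 is thereby relayed to C7 from either acetal epimer; C12 is enolisable and becomes sp2 in step 18. The step needs regioselective cleavage of the acetal (primary oxygen out, tertiary oxygen kept), secured by the steric access of TiCl4 to the CH2–O oxygen and by the better donor ability of the tert-alkyl oxygen, and it needs the enol silane to outrun the ring alkene, secured by its much higher nucleophilicity and the chair-like six-membered transition state. Low temperature should keep the allylic silyl ether and the new tert-alkyl ether from ionising.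

Step 17
Reactants: 27 bicyclic β-keto ester
Product: 28 bicyclic β-keto ester with CH2OTBS on C5
Conditions: TBSCl, imidazole, DMF, rt
Reagents that add atoms: tert-butyldimethylsilyl chloride, CC(C)(C)[Si](C)(C)Cl
Why: Silylation of the primary hydroxyl group keeps it from being triflated in step 18, and any enol silyl ether of the β-keto ester is cleaved again on aqueous work-up.

Step 18
Reactants: 28 bicyclic β-keto ester with CH2OTBS on C5
Product: 29 enol triflate (C11–OTf, C11=C12)
Conditions: Tf2O, i-Pr2NEt, CH2Cl2, −78 °C
Reagents that add atoms: trifluoromethanesulfonic anhydride, O=S(=O)(OS(=O)(=O)C(F)(F)F)C(F)(F)F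
Why: O-Sulfonylation of the enolised cyclic β-keto ester at −78 °C should give the enol triflate before the β-alkoxy group at C7 can be lost by E1cB elimination.

Step 19
Reactants: 29 enol triflate
Product: 31 bis-TBS ether of the target, via hydroxymethyl ester 30 (not isolated)
Conditions: Bu3SnCH2OH, Pd(PPh3)4 (cat.), LiCl, 1,4-dioxane, 95 °C
Reagents that add atoms: (tributylstannyl)methanol, CCCC[Sn](CCCC)(CCCC)CO
Why: Stille coupling of the ester-activated alkenyl triflate places the hydroxymethyl carbon C15 on C11, held cis to the ester by the ring, and the hydroxy ester should lactonise to the butenolide.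

Step 20
Reactants: 31 bis-TBS ether of the target
Product: 32 target
Conditions: HF·pyridine, pyridine, THF, 0 °C to rt
Reagents that add atoms: none
Why: Fluoride under mildly acidic conditions should cleave both silyl ethers without enolising the butenolide or ionising the allylic ether.

**Compound list**

1 | (3R)-5-methoxy-3-methyl-5-oxopentanoic acid (monomethyl (R)-3-methylglutarate) | COC(=O)C[C@H](C)CC(=O)O | starting material
2 | methyl (3R)-5-hydroxy-3-methylpentanoate | COC(=O)C[C@H](C)CCO | intermediate
3 | (4R)-4-methyloxan-2-one | O=C1C[C@H](C)CCO1 | intermediate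
4 | lithium enolate of 3 | [Li]OC1=C[C@H](C)CCO1 | intermediate
5 | (4R)-3,4-dimethyloxan-2-one (C3 epimers) | O=C1C(C)[C@H](C)CCO1 | intermediate
6 | lithium enolate of 5 | [Li]OC1=C(C)[C@H](C)CCO1 | intermediate
7 | (3R,4R)-3-(1-hydroxyethyl)-3,4-dimethyloxan-2-one (carbinol epimers) | O=C1[C@@](C)(C(C)O)[C@H](C)CCO1 | intermediate
8 | (3S,4R)-3-ethenyl-3,4-dimethyloxan-2-one | O=C1[C@@](C)(C=C)[C@H](C)CCO1 | intermediate
9 | (2S,3R)-2-ethenyl-5-hydroxy-N-methoxy-N,2,3-trimethylpentanamide | CON(C)C(=O)[C@@](C)(C=C)[C@H](C)CCO | intermediate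
10 | (2S,3R)-2-ethenyl-N-methoxy-N,2,3-trimethyl-5-oxopentanamide (fragment A) | CON(C)C(=O)[C@@](C)(C=C)[C@H](C)CC=O | intermediate
11 | pent-3-yn-2-one | CC#CC(C)=O | starting material
12 | 2-(trimethylsilyloxy)pent-1-en-3-yne | CC#CC(=C)O[Si](C)(C)C | intermediate
13 | methyl pyruvate | CC(=O)C(=O)OC | starting material
14 | methyl (2S)-2-methyl-4-oxo-2-(trimethylsilyloxy)hept-5-ynoate | CC#CC(=O)C[C@@](C)(C(=O)OC)O[Si](C)(C)C | intermediate
15 | methyl (2S)-2-hydroxy-2-methyl-4-oxohept-5-ynoate | CC#CC(=O)C[C@@](C)(C(=O)OC)O | intermediate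
16 | methyl (2S,4S)-2,4-dihydroxy-2-methylhept-5-ynoate | CC#C[C@@H](O)C[C@@](C)(C(=O)OC)O | intermediate
17 | sodium alkenylalanate from 16 (five-membered C=C–C–O–Al ring; Al on the methyl-bearing alkene carbon; the other hydroxyls drawn free) | CC1=C[C@H](C[C@@](C)(CO)O)O[Al-]1(OCCOC)OCCOC.[Na+] | intermediate
18 | (2S,4S,5Z)-6-iodo-2-methylhept-5-ene-1,2,4-triol | C/C(I)=C/[C@@H](O)C[C@@](C)(CO)O | intermediate
19 | (2S,4S,5Z)-1,4-bis(tert-butyldimethylsilyloxy)-6-iodo-2-methylhept-5-en-2-ol | C/C(I)=C/[C@@H](O[Si](C)(C)C(C)(C)C)C[C@@](C)(CO[Si](C)(C)C(C)(C)C)O | intermediate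
20 | (2S,4S,5Z)-4-(tert-butyldimethylsilyloxy)-6-iodo-2-methylhept-5-ene-1,2-diol (fragment B) | C/C(I)=C/[C@@H](O[Si](C)(C)C(C)(C)C)C[C@@](C)(CO)O | intermediate
21 | open-chain acetal: 1,3-dioxolane whose C2 (= C7, both epimers) carries the CH2–CH(Me)–C(Me)(vinyl)–C(O)N(OMe)Me chain of 10 and whose C4 (= C5) carries methyl and the (2S,3Z)-2-(TBSO)-4-iodopent-3-enyl chain of 20 | CON(C)C(=O)[C@@](C)(C=C)[C@H](C)CC1OC[C@](C)(C[C@H](O[Si](C)(C)C(C)(C)C)/C=C(/C)I)O1 | intermediate
22 | B-alkyl-9-BBN from 21 (boron on the terminal carbon of the former vinyl group) | CON(C)C(=O)[C@@](C)(CCB1C2CCCC1CCC2)[C@H](C)CC1OC[C@](C)(C[C@H](O[Si](C)(C)C(C)(C)C)/C=C(/C)I)O1 | intermediate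
23 | macrocyclic acetal: 12-membered ring C10–CH2–CH2–C1(Me)=C2(Z)–C3(OTBS)–C4–C5–O6–C7–C8–C9 bridged by the dioxolane CH2–O between C5 and C7; C10 bears methyl and the Weinreb amide | CON(C)C(=O)[C@]1(C)[C@H](C)CC2OC[C@@](C)(O2)C[C@H](O[Si](C)(C)C(C)(C)C)/C=C(/C)CC1 | intermediate
24 | macrocyclic β-keto ester: as 23 with C(=O)CH2CO2Me on C10 | COC(=O)CC(=O)[C@]1(C)[C@H](C)CC2OC[C@@](C)(O2)C[C@H](O[Si](C)(C)C(C)(C)C)/C=C(/C)CC1 | intermediate
25 | (Z)-trimethylsilyl enol ether of 24 | COC(=O)/C=C(\O[Si](C)(C)C)[C@]1(C)[C@H](C)CC2OC[C@@](C)(O2)C[C@H](O[Si](C)(C)C(C)(C)C)/C=C(/C)CC1 | intermediate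
26 | ring-opened oxocarbenium ion C7=O6(+) in the 12-membered ring, primary oxygen bound to TiCl4 | COC(=O)/C=C(\O[Si](C)(C)C)[C@]1(C)[C@H](C)CC=[O+][C@](C)(CO[Ti-](Cl)(Cl)(Cl)Cl)C[C@H](O[Si](C)(C)C(C)(C)C)/C=C(/C)CC1 | intermediate
27 | bicyclic β-keto ester: bicyclo[8.2.2] core with C11 ketone, CO2Me on C12 (keto–enol mixture), free CH2OH on C5, TBS ether on O3 | C/C1=C/[C@@H](O[Si](C)(C)C(C)(C)C)C[C@@](C)(CO)O[C@@H]2C[C@@H](C)[C@](C)(CC1)C(=O)C2C(=O)OC | intermediate
28 | primary TBS ether of 27 | C/C1=C/[C@@H](O[Si](C)(C)C(C)(C)C)C[C@@](C)(CO[Si](C)(C)C(C)(C)C)O[C@@H]2C[C@@H](C)[C@](C)(CC1)C(=O)C2C(=O)OC | intermediate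
29 | enol triflate of 28 (OTf on C11, C11=C12) | C/C1=C/[C@@H](O[Si](C)(C)C(C)(C)C)C[C@@](C)(CO[Si](C)(C)C(C)(C)C)O[C@@H]2C[C@@H](C)[C@](C)(CC1)C(OS(=O)(=O)C(F)(F)F)=C2C(=O)OC | intermediate
30 | hydroxymethyl ester (CH2OH on C11, CO2Me on C12) | C/C1=C/[C@@H](O[Si](C)(C)C(C)(C)C)C[C@@](C)(CO[Si](C)(C)C(C)(C)C)O[C@@H]2C[C@@H](C)[C@](C)(CC1)C(CO)=C2C(=O)OC | intermediate
31 | bis-TBS ether of the target (silyl on O3 and on the CH2O of C5) | C/C1=C/[C@@H](O[Si](C)(C)C(C)(C)C)C[C@@](C)(CO[Si](C)(C)C(C)(C)C)O[C@@H]2C[C@@H](C)[C@](C)(CC1)C1=C2C(=O)OC1 | intermediate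
32 | target (ad hoc numbering: 3S,5S,7R,9R,10S; Z alkene) | C/C1=C/[C@@H](O)C[C@@](C)(CO)O[C@@H]2C[C@@H](C)[C@](C)(CC1)C1=C2C(=O)OC1 | target

**Step count**

Total: 20 steps. Longest linear sequence: 14 steps (steps 1–6 and 13–20); fragment B takes steps 7–12.

**Steps most likely to fail**

Step 16. The enol silane arm may fail to reach C7 across the macrocycle, so that the ring alkene captures the oxocarbenium ion (transannular Prins reaction), the acetal re-closes, or the allylic silyl ether ionises on prolonged exposure to the Lewis acid. The fallback sets out from 21 and returns at 27; it closes the six-membered ring before the macrocycle. Acylation of the methyl acetate enolate by 21 (LiN(SiMe3)2, MeOAc, THF) should give the open-chain β-keto ester acetal F1. Me3SiOTf/Et3N and then TiCl4 should convert it, through its trimethylsilyl enol ether F2, into the monocyclic cyclohexanone hydroxy ether F3; here only an electron-poor alkenyl iodide and no ring constraint compete with the enol silane. Hydroboration with 9-BBN to the alkylborane F4 and B-alkyl Suzuki–Miyaura ring closure (PdCl2(dppf), AsPh3, Cs2CO3, high dilution) would then give 27. In this order C7 is no longer fixed by the ring; the preference for a pseudoaxial alkoxy group next to the ester-bearing C12 is relied on, and only the C7 epimer with O6 cis to the C10 side arm can close.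

Step 14. Hydroboration of the vinyl group on the quaternary carbon may be slow, oligomerisation may outrun ring closure, and one of the two acetal epimers may not close at all. The fallback sets out from 9 and 19 and returns at 23; it joins the carbon chain first and closes the ring by reversible acetal formation. Hydroboration of 9 with 9-BBN gives the alkylborane F5, which is coupled intermolecularly with 19 (PdCl2(dppf), AsPh3, Cs2CO3) to give the seco hydroxy amide F6. Ley–Griffith oxidation (n-Pr4N[RuO4], NMO) should give the aldehyde F7. Selective cleavage of the primary silyl ether (HF·pyridine, pyridine) should give the dihydroxy aldehyde F8. This is cyclised under thermodynamic control (PPTS, 4 Å MS, PhH, high dilution) to the macrocyclic acetal 23.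

Step 19. Transmetalation from the sp3 stannane to the crowded tetrasubstituted alkenylpalladium next to the quaternary C10 may be slow, so that the triflate is reduced or hydrolysed instead. The fallback sets out from 29 and returns at 31; it brings in C15 by carbon monoxide insertion instead of transmetalation. Reductive carbonylation (Pd(OAc)2, dppp, CO, Et3SiH, Et3N, DMF, 70 °C) should give the formyl ester F9. Luche reduction (NaBH4, CeCl3·7H2O, MeOH, −40 °C) of the aldehyde should give 30, which lactonises to 31.

Further compounds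
F1 | step 16 | open-chain β-keto ester acetal (21 with C(=O)CH2CO2Me in place of the Weinreb amide) | COC(=O)CC(=O)[C@@](C)(C=C)[C@H](C)CC1OC[C@](C)(C[C@H](O[Si](C)(C)C(C)(C)C)/C=C(/C)I)O1
F2 | step 16 | (Z)-trimethylsilyl enol ether of F1 | COC(=O)/C=C(\O[Si](C)(C)C)[C@@](C)(C=C)[C@H](C)CC1OC[C@](C)(C[C@H](O[Si](C)(C)C(C)(C)C)/C=C(/C)I)O1
F3 | step 16 | monocyclic cyclohexanone hydroxy ether (C7–C12 ring closed; vinyl on C10; alkenyl iodide side chain; free CH2OH) | C/C(I)=C/[C@@H](O[Si](C)(C)C(C)(C)C)C[C@@](C)(CO)O[C@@H]1C[C@@H](C)[C@](C)(C=C)C(=O)C1C(=O)OC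
F4 | step 16 | B-alkyl-9-BBN from F3 | C/C(I)=C/[C@@H](O[Si](C)(C)C(C)(C)C)C[C@@](C)(CO)O[C@@H]1C[C@@H](C)[C@](C)(CCB2C3CCCC2CCC3)C(=O)C1C(=O)OC
F5 | step 14 | B-alkyl-9-BBN from 9 | CON(C)C(=O)[C@@](C)(CCB1C2CCCC1CCC2)[C@H](C)CCO
F6 | step 14 | seco hydroxy amide (C1–CH2 bond formed; Z alkene; both TBS ethers; free tertiary and primary hydroxyls) | CON(C)C(=O)[C@@](C)(CC/C(C)=C\[C@@H](O[Si](C)(C)C(C)(C)C)C[C@@](C)(CO[Si](C)(C)C(C)(C)C)O)[C@H](C)CCO
F7 | step 14 | seco aldehyde from F6 | CON(C)C(=O)[C@@](C)(CC/C(C)=C\[C@@H](O[Si](C)(C)C(C)(C)C)C[C@@](C)(CO[Si](C)(C)C(C)(C)C)O)[C@H](C)CC=O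
F8 | step 14 | seco dihydroxy aldehyde (1,2-diol free) | CON(C)C(=O)[C@@](C)(CC/C(C)=C\[C@@H](O[Si](C)(C)C(C)(C)C)C[C@@](C)(CO)O)[C@H](C)CC=O
F9 | step 19 | formyl ester (CHO on C11, CO2Me on C12) | C/C1=C/[C@@H](O[Si](C)(C)C(C)(C)C)C[C@@](C)(CO[Si](C)(C)C(C)(C)C)O[C@@H]2C[C@@H](C)[C@](C)(CC1)C(C=O)=C2C(=O)OC
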